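**Retrosynthetic overview**
1. C1'–O ether: Mitsunobu coupling of umbelliferone with the primary allylic alcohol of a C15 triene-1,5-diol, then 5-O-acetylation and 8-O-desilylation. The coumarin bicycle is bought intact, so no ring is formed in the route.
2. C4'–C5' bond and the 5S centre: catalytic enantioselective vinylogous Mukaiyama aldol of a senecioate silyl dienol ether with an (R)-4-silyloxy enal; this also creates the 2E alkene.
3. C8'–C9' bond and the 8R centre: proposed new chiral phosphoric acid-catalysed linear prenylboration of ethyl (E)-3-methyl-4-oxobut-2-enoate (which already carries the 6E alkene) with a tertiary 1,1-dimethylallyl pinacol boronate made from prenol.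

Assumption: the sense of induction of both chiral catalysts follows their accepted facial models ((R)-TRIP delivers the allyl unit to the Re face; the (S,S)-bisphosphoramide·SiCl4 complex directs attack to the Si face); if the configuration of 6 or 13 were found opposite, the catalyst antipode would be used with no other change.

**Route**

Step 1
Reactants: 1 3-methylbut-2-en-1-ol (prenol)
Product: 2 methyl 3-methylbut-2-en-1-yl carbonate
Conditions: ClCO2Me (1.2 equiv), pyridine (1.5 equiv), CH2Cl2, 0 °C → rt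
Reagents that add atoms: methyl chloroformate, COC(=O)Cl
Why: Nucleophilic acyl substitution of the chloroformate by the primary allylic alcohol installs the carbonate leaving group needed for the copper step; no stereocentre is involved.

Step 2
Reactants: 2 methyl 3-methylbut-2-en-1-yl carbonate
Product: 3 4,4,5,5-tetramethyl-2-(2-methylbut-3-en-2-yl)-1,3,2-dioxaborolane
Conditions: B2pin2 (1.1 equiv), CuCl (5 mol %), 1,3-bis(2,4,6-trimethylphenyl)imidazolinium chloride (5.5 mol %), NaOt-Bu (15 mol %), THF, 0 °C → rt; distillation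
Reagents that add atoms: bis(pinacolato)diboron, CC1(C)OB(OC1(C)C)B1OC(C)(C)C(C)(C)O1
Why: Copper-catalysed γ-selective (formal SN2') allylic borylation: the carbene-ligated Cu–Bpin species adds across the trisubstituted alkene with boron on the dimethyl-substituted carbon and β-eliminates the carbonate, giving the tertiary allyl boronate, which as a pinacol ester does not undergo 1,3-boryl shift.

Step 3
Reactants: 4 ethyl (2E)-3-methyl-4-oxobut-2-enoate; 3 4,4,5,5-tetramethyl-2-(2-methylbut-3-en-2-yl)-1,3,2-dioxaborolane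
Product: 6 ethyl (2E,4R)-4-hydroxy-3,7-dimethylocta-2,6-dienoate, via pinacol borate ester 5 (not isolated)
Conditions: 3 (1.3 equiv), (R)-TRIP [(R)-3,3'-bis(2,4,6-triisopropylphenyl)-1,1'-binaphthyl-2,2'-diyl hydrogen phosphate] (5 mol %), 4 Å MS, toluene, −30 °C; then aq. NaHCO3
Reagents that add atoms: none
Why: Proposed new method: a chiral phosphoric acid-catalysed, allyl-transposing (linear) prenylboration in which tertiary boronate 3 reacts through a closed six-membered chair transition state, the catalyst P–OH hydrogen-bonding the pseudo-axial boronate oxygen (raising boron Lewis acidity) and P=O contacting the formyl C–H, so that the unsubstituted CH2 terminus adds to the Re face of 4 (Si face blocked by a 2,4,6-triisopropylphenyl group) to set C4 as R, while 1,3-transposition turns the CMe2–B carbon into the Me2C=CH alkene (no E/Z issue, and no reverse-prenyl isomer because the pinacol ester does not undergo borotropic shift at −30 °C); the closest known reaction type is chiral phosphoric acid-catalysed allyl- and crotylboration of aldehydes with pinacol boronates, which to my knowledge has not been shown with an α,α-dialkylallyl boronate as an enantioselective linear-prenyl donor or on a 2-methyl-3-alkoxycarbonyl enal.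

Step 4
Reactants: 6 ethyl (2E,4R)-4-hydroxy-3,7-dimethylocta-2,6-dienoate
Product: 7 ethyl (2E,4R)-4-[(tert-butyldimethylsilyl)oxy]-3,7-dimethylocta-2,6-dienoate
Conditions: TBSOTf (1.2 equiv), 2,6-lutidine (1.5 equiv), CH2Cl2, −78 → 0 °C
Reagents that add atoms: tert-butyldimethylsilyl trifluoromethanesulfonate, CC(C)(C)[Si](C)(C)OS(=O)(=O)C(F)(F)F
Why: O-Silylation (silyl ether protection) of the hindered secondary allylic alcohol with the reactive silyl triflate under buffered conditions leaves the E-enoate and the C4 centre untouched.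

Step 5
Reactants: 7 ethyl (2E,4R)-4-[(tert-butyldimethylsilyl)oxy]-3,7-dimethylocta-2,6-dienoate
Product: 8 (2E,4R)-4-[(tert-butyldimethylsilyl)oxy]-3,7-dimethylocta-2,6-dien-1-ol
Conditions: i-Bu2AlH (2.5 equiv), CH2Cl2, −78 °C; aq. potassium sodium tartrate (KNaC4H4O6)
Reagents that add atoms: none
Why: 1,2-Hydride reduction of the conjugated ester by i-Bu2AlH gives the allylic alcohol; silyl ether, alkenes and the stereocentre are inert.

Step 6
Reactants: 8 (2E,4R)-4-[(tert-butyldimethylsilyl)oxy]-3,7-dimethylocta-2,6-dien-1-ol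
Product: 9 (2E,4R)-4-[(tert-butyldimethylsilyl)oxy]-3,7-dimethylocta-2,6-dienal
Conditions: activated MnO2 (15 equiv), CH2Cl2, rt
Reagents that add atoms: none
Why: Chemoselective MnO2 oxidation of the primary allylic alcohol gives the enal without E/Z isomerisation or epimerisation of the γ-silyloxy centre.

Step 7
Reactants: 10 methyl 3-methylbut-2-enoate
Product: 11 tert-butyl[(1-methoxy-3-methylbuta-1,3-dien-1-yl)oxy]dimethylsilane (ketene acetal geometry not controlled; it is erased in step 8)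
Conditions: LiN(i-Pr)2 (1.1 equiv), THF, −78 °C; TBSCl, DMPU, −78 °C → rt; distillation
Reagents that add atoms: tert-butyldimethylsilyl chloride, CC(C)(C)[Si](C)(C)Cl
Why: γ-Deprotonation of the senecioate and O-silylation of the extended enolate (silyl ketene acetal formation) gives the silyl dienol ether.

Step 8
Reactants: 9 (2E,4R)-4-[(tert-butyldimethylsilyl)oxy]-3,7-dimethylocta-2,6-dienal; 11 tert-butyl[(1-methoxy-3-methylbuta-1,3-dien-1-yl)oxy]dimethylsilane
Product: 13 methyl (2E,5S,6E,8R)-8-[(tert-butyldimethylsilyl)oxy]-5-hydroxy-3,7,11-trimethyldodeca-2,6,10-trienoate, via trichlorosilyl ether 12 (not isolated)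
Conditions: 11 (1.2 equiv), SiCl4 (1.1 equiv), (S,S)-bisphosphoramide [two (S)-N,N'-dimethyl-1,1'-binaphthyl-2,2'-diamine phosphoramide units joined through N-methyl nitrogens by a (CH2)5 chain] (5 mol %), i-Pr2NEt (10 mol %), CH2Cl2, −78 °C; then sat. aq. NaHCO3
Reagents that add atoms: silicon tetrachloride, Cl[Si](Cl)(Cl)Cl (its atoms are kept only in 12 and are lost on work-up)
Why: Catalytic enantioselective vinylogous Mukaiyama aldol under Lewis base-activated SiCl4: the chiral phosphoramide-bound trichlorosilyl cation activates the enal, the dienol ether attacks through its γ-CH2 in an open transition state on the Si face (catalyst control, the remote C8 centre having little influence) to set 5S, and the 2E enoate forms with the larger chain trans to the ester.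

Step 9
Reactants: 13 methyl (2E,5S,6E,8R)-8-[(tert-butyldimethylsilyl)oxy]-5-hydroxy-3,7,11-trimethyldodeca-2,6,10-trienoate
Product: 14 (2E,5S,6E,8R)-8-[(tert-butyldimethylsilyl)oxy]-3,7,11-trimethyldodeca-2,6,10-triene-1,5-diol
Conditions: i-Bu2AlH (3.5 equiv), CH2Cl2, −78 °C; aq. potassium sodium tartrate (KNaC4H4O6)
Reagents that add atoms: none
Why: 1,2-Reduction of the enoate by i-Bu2AlH gives the primary allylic alcohol while the free 5-OH is simply carried as its aluminium alkoxide; no stereocentre is touched.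

Step 10
Reactants: 14 (2E,5S,6E,8R)-8-[(tert-butyldimethylsilyl)oxy]-3,7,11-trimethyldodeca-2,6,10-triene-1,5-diol; 15 7-hydroxy-2H-chromen-2-one (umbelliferone)
Product: 16 7-{[(2E,5S,6E,8R)-8-[(tert-butyldimethylsilyl)oxy]-5-hydroxy-3,7,11-trimethyldodeca-2,6,10-trien-1-yl]oxy}-2H-chromen-2-one
Conditions: PPh3 (1.1 equiv), DIAD (1.1 equiv), 15 (1.1 equiv), THF, 0 °C
Reagents that add atoms: none
Why: Mitsunobu etherification: the unhindered primary allylic alcohol is activated as the oxyphosphonium ion and displaced (SN2) by the acidic phenol much faster than the secondary 5-OH, and the 2E geometry makes intramolecular etherification impossible.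

Step 11
Reactants: 16 7-{[(2E,5S,6E,8R)-8-[(tert-butyldimethylsilyl)oxy]-5-hydroxy-3,7,11-trimethyldodeca-2,6,10-trien-1-yl]oxy}-2H-chromen-2-one
Product: 17 (2E,5S,6E,8R)-8-[(tert-butyldimethylsilyl)oxy]-3,7,11-trimethyl-1-[(2-oxo-2H-chromen-7-yl)oxy]dodeca-2,6,10-trien-5-yl acetate
Conditions: Ac2O (2 equiv), pyridine, DMAP (cat.), CH2Cl2, 0 °C → rt
Reagents that add atoms: acetic anhydride, CC(=O)OC(C)=O
Why: DMAP-catalysed acylation of the only free hydroxyl proceeds at oxygen with retention at C5.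

Step 12
Reactants: 17 (2E,5S,6E,8R)-8-[(tert-butyldimethylsilyl)oxy]-3,7,11-trimethyl-1-[(2-oxo-2H-chromen-7-yl)oxy]dodeca-2,6,10-trien-5-yl acetate
Product: 18 (2E,5S,6E,8R)-8-hydroxy-3,7,11-trimethyl-1-[(2-oxo-2H-chromen-7-yl)oxy]dodeca-2,6,10-trien-5-yl acetate (CNP0291294.2)
Conditions: HF·pyridine, pyridine, THF, 0 °C → rt
Reagents that add atoms: none
Why: Buffered fluoride desilylation cleaves only the Si–O bond, so the allylic acetate, aryl allyl ether and lactone survive, and acetyl migration from O5 to O8 is impossible across the E-alkene.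

**Compound list**
1 | 3-methylbut-2-en-1-ol (prenol) | CC(C)=CCO | starting material
2 | methyl 3-methylbut-2-en-1-yl carbonate | COC(=O)OCC=C(C)C | intermediate
3 | 4,4,5,5-tetramethyl-2-(2-methylbut-3-en-2-yl)-1,3,2-dioxaborolane | C=CC(C)(C)B1OC(C)(C)C(C)(C)O1 | intermediate
4 | ethyl (2E)-3-methyl-4-oxobut-2-enoate | CCOC(=O)/C=C(\C)C=O | starting material
5 | ethyl (2E,4R)-3,7-dimethyl-4-[(4,4,5,5-tetramethyl-1,3,2-dioxaborolan-2-yl)oxy]octa-2,6-dienoate (pinacol borate ester, not isolated) | CCOC(=O)/C=C(\C)[C@H](OB1OC(C)(C)C(C)(C)O1)CC=C(C)C | intermediate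
6 | ethyl (2E,4R)-4-hydroxy-3,7-dimethylocta-2,6-dienoate | CCOC(=O)/C=C(\C)[C@H](O)CC=C(C)C | intermediate
7 | ethyl (2E,4R)-4-[(tert-butyldimethylsilyl)oxy]-3,7-dimethylocta-2,6-dienoate | CCOC(=O)/C=C(\C)[C@H](O[Si](C)(C)C(C)(C)C)CC=C(C)C | intermediate
8 | (2E,4R)-4-[(tert-butyldimethylsilyl)oxy]-3,7-dimethylocta-2,6-dien-1-ol | OC/C=C(\C)[C@H](O[Si](C)(C)C(C)(C)C)CC=C(C)C | intermediate
9 | (2E,4R)-4-[(tert-butyldimethylsilyl)oxy]-3,7-dimethylocta-2,6-dienal | O=C/C=C(\C)[C@H](O[Si](C)(C)C(C)(C)C)CC=C(C)C | intermediate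
10 | methyl 3-methylbut-2-enoate | COC(=O)C=C(C)C | starting material
11 | tert-butyl[(1-methoxy-3-methylbuta-1,3-dien-1-yl)oxy]dimethylsilane | COC(=CC(C)=C)O[Si](C)(C)C(C)(C)C | intermediate
12 | methyl (2E,5S,6E,8R)-8-[(tert-butyldimethylsilyl)oxy]-3,7,11-trimethyl-5-[(trichlorosilyl)oxy]dodeca-2,6,10-trienoate (trichlorosilyl ether, not isolated) | Cl[Si](Cl)(Cl)O[C@H](/C=C(\C)[C@H](O[Si](C)(C)C(C)(C)C)CC=C(C)C)C/C(C)=C/C(=O)OC | intermediate
13 | methyl (2E,5S,6E,8R)-8-[(tert-butyldimethylsilyl)oxy]-5-hydroxy-3,7,11-trimethyldodeca-2,6,10-trienoate | O[C@H](/C=C(\C)[C@H](O[Si](C)(C)C(C)(C)C)CC=C(C)C)C/C(C)=C/C(=O)OC | intermediate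
14 | (2E,5S,6E,8R)-8-[(tert-butyldimethylsilyl)oxy]-3,7,11-trimethyldodeca-2,6,10-triene-1,5-diol | O[C@H](/C=C(\C)[C@H](O[Si](C)(C)C(C)(C)C)CC=C(C)C)C/C(C)=C/CO | intermediate
15 | 7-hydroxy-2H-chromen-2-one (umbelliferone) | Oc1ccc2ccc(=O)oc2c1 | starting material
16 | 7-{[(2E,5S,6E,8R)-8-[(tert-butyldimethylsilyl)oxy]-5-hydroxy-3,7,11-trimethyldodeca-2,6,10-trien-1-yl]oxy}-2H-chromen-2-one | O[C@H](/C=C(\C)[C@H](O[Si](C)(C)C(C)(C)C)CC=C(C)C)C/C(C)=C/COc1ccc2ccc(=O)oc2c1 | intermediate
17 | (2E,5S,6E,8R)-8-[(tert-butyldimethylsilyl)oxy]-3,7,11-trimethyl-1-[(2-oxo-2H-chromen-7-yl)oxy]dodeca-2,6,10-trien-5-yl acetate | CC(=O)O[C@H](/C=C(\C)[C@H](O[Si](C)(C)C(C)(C)C)CC=C(C)C)C/C(C)=C/COc1ccc2ccc(=O)oc2c1 | intermediate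
18 | (2E,5S,6E,8R)-8-hydroxy-3,7,11-trimethyl-1-[(2-oxo-2H-chromen-7-yl)oxy]dodeca-2,6,10-trien-5-yl acetate | CC(=O)O[C@H](/C=C(\C)[C@H](O)CC=C(C)C)C/C(C)=C/COc1ccc2ccc(=O)oc2c1 | target

**Step count and risks**

Total steps: 12. Longest linear sequence: 11 steps (1 → 2 → 3 → 6 → 7 → 8 → 9 → 13 → 14 → 16 → 17 → 18, that is steps 1–6 and 8–12); counted from aldehyde 4 it is 9 steps.

The three steps most likely to fail:

Step 3 (the proposed new method). The α,α-dimethyl group slows the chair transition state, so an uncatalysed racemic background reaction or weak facial control could erode the ee. The fallback sets out from 4 and comes back at 6 and uses only known chemistry. Aldehyde 4 and boronate 3 are heated without catalyst (toluene, 60 °C), the known thermal allylboration of α,α-disubstituted allyl boronates with allylic transposition, to give racemic ethyl (2E)-3,7-dimethyl-4-[(4,4,5,5-tetramethyl-1,3,2-dioxaborolan-2-yl)oxy]octa-2,6-dienoate F1, which on aqueous work-up gives racemic ethyl (2E)-4-hydroxy-3,7-dimethylocta-2,6-dienoate F2. Oxidation with Dess–Martin periodinane (NaHCO3-buffered, CH2Cl2, 0 °C) gives ethyl (2E)-3,7-dimethyl-4-oxoocta-2,6-dienoate F3. Corey–Bakshi–Shibata reduction ((S)-2-methyl-CBS-oxazaborolidine, catecholborane, toluene, −78 °C; the alkenyl group acts as the large substituent, the CH2 group as the small one) then sets the R carbinol and returns 6. The stereocentre thus comes from a ketone reduction and not from C–C bond formation.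

Step 8 (vinylogous aldol). The β,β-disubstituted, γ-silyloxy enal may react slowly, and the face selectivity or the 2E/2Z ratio may be insufficient. The fallback sets out from 9 and comes back at 14, bypassing 13. Enal 9 undergoes the known chiral phosphoric acid-catalysed propargylboration with allenylboronic acid pinacol ester ((S)-TRIP, 4 Å MS, toluene, −30 °C, Si-face attack) to give 2-{[(4S,5E,7R)-7-[(tert-butyldimethylsilyl)oxy]-6,10-dimethylundeca-5,9-dien-1-yn-4-yl]oxy}-4,4,5,5-tetramethyl-1,3,2-dioxaborolane F4, hydrolysed on work-up to (4S,5E,7R)-7-[(tert-butyldimethylsilyl)oxy]-6,10-dimethylundeca-5,9-dien-1-yn-4-ol F5. Negishi zirconium-catalysed methylalumination of the terminal alkyne (Me3Al, Cp2ZrCl2, CH2Cl2, 0 °C → rt; syn addition with aluminium on the terminal carbon) gives the dimethylaluminium alkoxide of the (E)-alkenyldimethylalane F6. This is trapped in the same flask with paraformaldehyde, with retention of alkene geometry, to give diol 14 directly.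

Step 10 (chemoselective Mitsunobu on the unprotected 1,5-diol). The secondary allylic 5-OH may compete through substitution or elimination. The fallback sets out from 13 and comes back at 16, replacing chemoselectivity by protection. Alcohol 13 is silylated (TESCl, imidazole, CH2Cl2, 0 °C) to methyl (2E,5S,6E,8R)-8-[(tert-butyldimethylsilyl)oxy]-3,7,11-trimethyl-5-[(triethylsilyl)oxy]dodeca-2,6,10-trienoate F7. Reduction with i-Bu2AlH (CH2Cl2, −78 °C) gives (2E,5S,6E,8R)-8-[(tert-butyldimethylsilyl)oxy]-3,7,11-trimethyl-5-[(triethylsilyl)oxy]dodeca-2,6,10-trien-1-ol F8. Mitsunobu coupling with 15 (PPh3, DIAD, THF, 0 °C) gives 7-{[(2E,5S,6E,8R)-8-[(tert-butyldimethylsilyl)oxy]-3,7,11-trimethyl-5-[(triethylsilyl)oxy]dodeca-2,6,10-trien-1-yl]oxy}-2H-chromen-2-one F9. Selective cleavage of the triethylsilyl ether (PPTS, MeOH/CH2Cl2, 0 °C) then returns 16.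

**Further compounds**
F1 | step 3 | racemic ethyl (2E)-3,7-dimethyl-4-[(4,4,5,5-tetramethyl-1,3,2-dioxaborolan-2-yl)oxy]octa-2,6-dienoate | CCOC(=O)/C=C(\C)C(OB1OC(C)(C)C(C)(C)O1)CC=C(C)C
F2 | step 3 | racemic ethyl (2E)-4-hydroxy-3,7-dimethylocta-2,6-dienoate | CCOC(=O)/C=C(\C)C(O)CC=C(C)C
F3 | step 3 | ethyl (2E)-3,7-dimethyl-4-oxoocta-2,6-dienoate | CCOC(=O)/C=C(\C)C(=O)CC=C(C)C
F4 | step 8 | 2-{[(4S,5E,7R)-7-[(tert-butyldimethylsilyl)oxy]-6,10-dimethylundeca-5,9-dien-1-yn-4-yl]oxy}-4,4,5,5-tetramethyl-1,3,2-dioxaborolane | CC1(C)OB(O[C@H](/C=C(\C)[C@H](O[Si](C)(C)C(C)(C)C)CC=C(C)C)CC#C)OC1(C)C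
F5 | step 8 | (4S,5E,7R)-7-[(tert-butyldimethylsilyl)oxy]-6,10-dimethylundeca-5,9-dien-1-yn-4-ol | O[C@H](/C=C(\C)[C@H](O[Si](C)(C)C(C)(C)C)CC=C(C)C)CC#C
F6 | step 8 | dimethylaluminium (1E,4S,5E,7R)-7-[(tert-butyldimethylsilyl)oxy]-1-(dimethylalumanyl)-2,6,10-trimethylundeca-1,5,9-trien-4-olate | C[Al](C)O[C@H](/C=C(\C)[C@H](O[Si](C)(C)C(C)(C)C)CC=C(C)C)C/C(C)=C/[Al](C)C
F7 | step 10 | methyl (2E,5S,6E,8R)-8-[(tert-butyldimethylsilyl)oxy]-3,7,11-trimethyl-5-[(triethylsilyl)oxy]dodeca-2,6,10-trienoate | CC[Si](CC)(CC)O[C@H](/C=C(\C)[C@H](O[Si](C)(C)C(C)(C)C)CC=C(C)C)C/C(C)=C/C(=O)OC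
F8 | step 10 | (2E,5S,6E,8R)-8-[(tert-butyldimethylsilyl)oxy]-3,7,11-trimethyl-5-[(triethylsilyl)oxy]dodeca-2,6,10-trien-1-ol | CC[Si](CC)(CC)O[C@H](/C=C(\C)[C@H](O[Si](C)(C)C(C)(C)C)CC=C(C)C)C/C(C)=C/CO
F9 | step 10 | 7-{[(2E,5S,6E,8R)-8-[(tert-butyldimethylsilyl)oxy]-3,7,11-trimethyl-5-[(triethylsilyl)oxy]dodeca-2,6,10-trien-1-yl]oxy}-2H-chromen-2-one | CC[Si](CC)(CC)O[C@H](/C=C(\C)[C@H](O[Si](C)(C)C(C)(C)C)CC=C(C)C)C/C(C)=C/COc1ccc2ccc(=O)oc2c1
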